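## Structural features

The target is a diaryl ether. It joins C8 of a 6-hydroxy-3-pentylisocoumarin (ring A fused to an enol lactone: C1 carbonyl, O2, C3 bearing pentyl, C4–H) to C5' of ring B, an olivetolic acid unit (C1' CO2H, C2' OH, C3' H, C4' OH, C6' pentyl). There is no stereocentre and no stereogenic double bond, so no stereocentres stand next to each other; the problem is one of regiochemistry and functional-group tolerance. Ring B is pentasubstituted, and the ether oxygen is flanked on both sides: by C4'–OH and C6'–pentyl on ring B, and by the carbonyl-bearing C8a on ring A. The fragile groups are the 2,4-dihydroxy-6-alkylbenzoic acid (decarboxylates on heating or in strong acid), the enol lactone (opened by hydroxide or alkoxide, with a reducible C3=C4 bond), and the electron-rich free phenols (oxidised in air under base). The real difficulty is the doubly ortho-substituted aryl–O–aryl bond between two electron-rich rings, which copper- or palladium-mediated etherification handles poorly, together with keeping the two carboxyl carbons (lactone C1, acid C1') distinct. The key step exploits the fact that ring A carbons C5–C8 carry H, O, H, O in the same order as C3–C6 of a 4-alkoxy-6-aryloxy-2-pyranone, while C8a and C4a carry C1 and C4, which together with C3 and its pentyl chain map onto a 2,4-diynoate. Ring A can therefore be grown onto the ether oxygen instead of being coupled to it.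

## Logic of the disconnections

**20 ⇒ 19.** Four O–CH2Ph bonds are cut (three phenol ethers, one carboxylic ester). The three phenols and the acid are carried as benzyl derivatives because these survive carbonate base, 150 °C and gold catalysis, and fall together to one reagent. The gain is that the polar, oxidisable, decarboxylation-prone 20 exists only in the last flask. The forward step must cleave cold and must not touch the enol lactone or its C3=C4 bond.

**19 ⇒ 18.** The O2–C3 bond of the lactone is cut, which returns a methyl ester at C1 and a C3≡C4 triple bond. The heterocycle and its pentyl group then come from a linear heptynyl chain, and 18 is a plain benzoate with two ortho substituents. The forward step must close 6-endo, not 5-exo, and only the ring A ester (the one with an alkyne beside it) may take part.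

**18 ⇒ 11 + 16.** C4a–C5 and C8–C8a are cut and a CO2 bridge is put back between C5 and C8. This places both ring A oxygens, including the diaryl ether oxygen, on diene 11 and the ester and alkyne on dienophile 16, so the fully substituted ring A arises in one convergent step. The forward step must deliver one regiochemistry (ester next to the aryloxy carbon), must use only the ester-bearing triple bond of 16, and both partners must tolerate the heat needed.

**16 ⇒ 15 ⇒ 13 + 14, and 13 ⇒ 12.** The ester O–CH3 bond is cut, then the sp–sp bond between the two triple bonds, then the C–Br bond. This reduces 16 to two small commercial alkynes, 12 and 14. The forward coupling must be a selective heterocoupling, and the three-carbon partner is used as the free acid because its ester would be consumed by the amine base.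

**11 ⇒ 5 + 10.** The bond between pyranone C6 and the ether oxygen is cut. The future diaryl ether is thus formed as a substitution on a vinylogous acid chloride, not as a hindered aryl–O coupling. The forward step needs a dry, oxygen-free medium, and the phenoxide attack must end in substitution and not in permanent ring opening.

**10 ⇒ 9 ⇒ 6.** The O–benzyl bond is cut, then the pyranone ring is traced to two molecules of 6 (one C–C and one C–O bond, with the surplus carboxyl carbon lost as CO2). The forward sequence must keep the ring chloride through hydrolysis and decarboxylation, and must alkylate the 4-oxygen, not the 2-oxygen.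

**5 ⇒ 3 ⇒ 2 ⇒ 1.** The C5'–O bond is cut (by way of C5'–B), then C5'–Br, then the three benzyl groups. Ring B comes complete from 1 and only one oxygen has to be added. The forward sequence needs bromination at C5' and not C3', and a borylation that copes with a bromide between two ortho substituents.

## Other disconnections considered

Alternative 1: ring B by rhodium carbonylative five-plus-one benzannulation.
- Cut: C3'–C4' and C4'–C5' of ring B. C4' and its hydroxyl come from CO; the other five ring carbons come from 1-[(6-benzyloxy-1-oxo-3-pentyl-1H-isochromen-8-yl)oxy]-2-pentylpent-1-en-4-yn-3-yl acetate A2.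
- Forward key step: under [RhCl(CO)2]2 and CO, the propargylic acetate of A2 would undergo a 1,2-acyloxy shift, the rhodium-bound five-carbon unit would insert CO to a dienyl ketene, and 6π-electrocyclisation with tautomerisation would give 4-[(6-benzyloxy-1-oxo-3-pentyl-1H-isochromen-8-yl)oxy]-3-hydroxy-5-pentylphenyl acetate A1.
- In favour: ring B would be assembled with its substitution pattern fixed by construction. The ether oxygen is in place before the ring exists, and the two ring B oxygens emerge differentiated (free 4'-OH, 2'-acetate). The step is catalytic and neutral.
- Against: A1 has hydrogen, not carboxyl, at C1'. A later carboxylation must choose C1' (between the acetoxy and pentyl carbons) over C3' (between two oxygens, the more reactive site), which calls for blocking or directed metalation. A2 is an O-vinyl ether of the chelated C8 hydroxyl of a finished isocoumarin and has an ionisable propargylic acetate next to an enol ether, so its preparation and handling are delicate. The step needs toxic CO and rhodium.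
- Comparison: on mechanism the two plans are equal in concept: an arene is formed by a pericyclic closure made irreversible by a follow-up event (tautomerisation there, loss of CO2 here), and neither needs a hindered aryl–O coupling. Alternative 1 is the better plan on one point: the ring B pattern does not depend on the regiochemistry of an electrophilic substitution, as step 2 of the chosen route does. The chosen plan is better on functional completeness (18 already carries the ester and alkyne for lactonisation, while A1 lacks a carbon), on convergence and step count (the alternative carries a complete isocoumarin through a long linear sequence), and on safety.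

Alternative 2: ring B as a cyclohexanedione by Michael–Claisen annulation, aromatised late.
- Cut: C1'–C6' and C2'–C3' of ring B at the cyclohexane-1,3-dione oxidation level.
- Forward key step: the sodium enolate of a malonic dibenzyl ester would add to C4 of (Z)-3-(2-bromo-5-methoxyphenoxy)non-3-en-2-one A4. After proton transfer the methyl ketone enolate would close onto one malonate ester (Claisen condensation) to give benzyl 5-(2-bromo-5-methoxyphenoxy)-2-hydroxy-4-oxo-6-pentylcyclohex-2-ene-1-carboxylate A3 as a diastereomer mixture. Its stereocentres do not matter because dehydrogenation to the resorcylate removes them.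
- In favour: a one-flask annulation from cheap reagents. Carboxyl at C1', pentyl at C6' and both oxygens are placed by construction. The ether is made early by simple O-alkylation of an unhindered phenol, then aldol condensation.
- Against: in A3 the aryloxy group at C5' sits next to C6'–H in a ring that gains aromaticity by any elimination. Loss of the phenol would aromatise ring B without an oxidant and destroy the ether, so the dehydrogenation would have to outrun it. The α-aryloxy enone A4 is a weaker Michael acceptor than a plain enone. Ring A in A3 is only a bromo methoxy benzene: C1 would have to come from carbonylation at C8a, C4a would need a C–H functionalisation ortho to the new carboxyl, and the C6 methyl ether would need BBr3 at the end, beside a decarboxylation-prone acid.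
- Comparison: on structure this is the mirror image of the chosen plan (ring B built, ring A elaborated). It is the better plan in reagent cost and in fixing the ring B pattern without an aromatic substitution, and the equal of the chosen plan in avoiding a crowded aryl–O coupling. On mechanism the chosen plan is better: its arene forms at the correct oxidation level by CO2 loss, with no leaving group that could be ejected in place of the desired event, whereas A3 needs a separate redox adjustment with a competing elimination. On step economy the chosen plan is clearly shorter after the key step (two steps against a multi-step isocoumarin construction).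

Alternative 3: two-directional Negishi coupling for both pentyl chains.
- Cut: C3–pentyl and C6'–pentyl.
- Forward key step: benzyl 2-bromo-3-[(3-chloro-6-methoxy-1-oxo-1H-isochromen-8-yl)oxy]-4,6-dimethoxybenzoate A6 would couple twice with a primary five-carbon alkylzinc bromide under Pd(OAc)2 and the ligand CPhos. Oxidative addition at the enol-type C3–Cl and the aryl C6'–Br, transmetalation and reductive elimination would give benzyl 2,4-dimethoxy-5-[(6-methoxy-3-pentyl-1-oxo-1H-isochromen-8-yl)oxy]-6-pentylbenzoate A5.
- In favour: both chains from one reagent in one operation. Organozinc reagents tolerate esters and the lactone. Any chain length could be installed late, which is a better position for analogue work than the chosen plan offers. As a reaction class the key step is better precedented than a cycloaddition with an untried diene, so on predictability of the key step alone it is at least the equal of the chosen plan.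
- Against: the step forms no ring and none of the hard bonds. Both rings and the crowded diaryl ether must already exist in A6, where the ether oxygen is flanked by a bromide and an ester-bearing carbon, so the central difficulty is only moved upstream and made worse. The C6'–Br bond lies between two ortho substituents, so the second coupling should be slow and open to reduction. The 3-chloro enol lactone is an acylating agent and may not survive the organometallic. Three methyl ethers would call for BBr3 at the end.
- Comparison: on step economy after the key step the two plans are about equal (one or two deprotections), and on mechanism the alternative is the more routine. On structure the chosen plan is better: its key step creates ring A and leaves the ether bond intact, and its final deprotection (BCl3 with a scavenger at low temperature) is milder than demethylation.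

Key step: step 10

Remark on names: the ring B aryloxy group of 18 has pentyl at position 2, benzyloxycarbonyl at position 3 and benzyloxy groups at positions 4 and 6. These are the only locants consistent with the structure, since pentyl and a benzyloxy group cannot share a ring carbon.

Remark on the chemistry: the target has no stereocentre. Bridged lactones 17 and F2 are racemic and written without descriptors. Two molecules of malonyl dichloride 6 are consumed for each molecule of 9; their self-condensation is taken to give the pyranone 3-carbonyl chloride 7 first, so hydrolysis and loss of CO2 are part of step 4. The diynoate is assembled through the free acid, which avoids both amine addition to a propiolic ester and the lachrymatory methyl bromopropiolate.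

## Route

Step 1
Reactants: 1 olivetolic acid (2,4-dihydroxy-6-pentylbenzoic acid)
Product: 2 benzyl 2,4-bis(benzyloxy)-6-pentylbenzoate
Conditions: BnBr (3.6 equiv), K2CO3, DMF, rt then 60 °C
Reagents that add atoms: benzyl bromide, BrCc1ccccc1
Why: Carboxylate O-alkylation and Williamson ether synthesis; the carboxylate and the 4-OH react at room temperature (which also protects the acid from decarboxylation) and the chelated 2-OH follows on warming with excess benzyl bromide.

Step 2
Reactants: 2 benzyl 2,4-bis(benzyloxy)-6-pentylbenzoate
Product: 3 benzyl 2,4-bis(benzyloxy)-5-bromo-6-pentylbenzoate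
Conditions: NBS (1.05 equiv), MeCN, 0 °C to rt, dark
Reagents that add atoms: N-bromosuccinimide, O=C1CCC(=O)N1Br
Why: Electrophilic aromatic bromination; C5 is para to the 2-benzyloxy group and ortho to the 4-benzyloxy group and is less crowded than C3 between two benzyloxy groups, the usual outcome for 2,4-dialkoxy-6-alkylbenzoates. A polar solvent in the dark suppresses radical bromination at the benzylic positions.

Step 3
Reactants: 3 benzyl 2,4-bis(benzyloxy)-5-bromo-6-pentylbenzoate
Product: 5 benzyl 2,4-bis(benzyloxy)-5-hydroxy-6-pentylbenzoate, via pinacol boronate 4 (not isolated)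
Conditions: B2pin2, KOAc, Pd(OAc)2 (5 mol %), SPhos, 1,4-dioxane, 90 °C; then 30% aq. H2O2, NaHCO3, THF, 0 °C to rt
Reagents that add atoms: hydrogen peroxide, OO (the phenol oxygen of 5); bis(pinacolato)diboron, CC1(C)OB(OC1(C)C)B1OC(C)(C)C(C)(C)O1 (the boryl group of 4 only)
Why: Miyaura borylation, then oxidation of the C–B bond by 1,2-aryl shift from boron to oxygen; the electron-rich biarylphosphine is chosen for a bromide with two ortho substituents. The hindered benzyl ester and the benzyl ethers are inert to acetate and to buffered peroxide at 0 °C; 5 is kept under inert gas because it is an electron-rich phenol.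

Step 4
Reactants: 6 malonyl dichloride (two molecules are joined)
Product: 9 6-chloro-4-hydroxy-2H-pyran-2-one, via pyranone acid chloride 7 (not isolated), via pyranone carboxylic acid 8 (not isolated)
Conditions: neat, rt, 3 d (HCl to scrubber); then H2O, acetone, 0 °C; then 50 °C
Reagents that add atoms: malonyl dichloride, O=C(Cl)CC(=O)Cl (the second molecule of 6); water, O (the carboxyl oxygen of 8 only)
Why: Self-condensation of two molecules of 6 with loss of two HCl: the methylene carbon of one molecule (future C3, with C2 and the exocyclic carbonyl) is acylated by the other (future C4, C5, C6), and the enol oxygen of that second unit closes onto an acyl chloride carbon of the first, which should give 7. Cold water hydrolyses the exocyclic acyl chloride, and the resulting β-keto acid 8 loses CO2 on gentle warming. The 6-chloride is a vinylogous acyl chloride deactivated by the 4-hydroxy donor and should survive brief contact with cold aqueous acid.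

Step 5
Reactants: 9 6-chloro-4-hydroxy-2H-pyran-2-one
Product: 10 4-(benzyloxy)-6-chloro-2H-pyran-2-one
Conditions: BnOH, PPh3, DIAD, THF, 0 °C to rt
Reagents that add atoms: benzyl alcohol, OCc1ccccc1
Why: Mitsunobu O-alkylation; the acidic 4-hydroxy-2-pyranone (a vinylogous carboxylic acid) is alkylated on its 4-oxygen by the benzyloxyphosphonium ion under neutral conditions, so no free alkoxide is present that could displace the 6-chloride.

Step 6
Reactants: 5 benzyl 2,4-bis(benzyloxy)-5-hydroxy-6-pentylbenzoate; 10 4-(benzyloxy)-6-chloro-2H-pyran-2-one
Product: 11 benzyl 2,4-bis(benzyloxy)-5-{[4-(benzyloxy)-2-oxo-2H-pyran-6-yl]oxy}-6-pentylbenzoate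
Conditions: K2CO3, MeCN (dry, degassed), 0 °C to rt
Reagents that add atoms: none
Why: Nucleophilic vinylic substitution by addition–elimination; C6 of 10 is the δ-carbon of a dienoate and carries chloride on an acyl-level carbon, so the phenoxide adds there and chloride leaves. Attack at the lactone carbonyl would open the ring to an acyl chloride or ketene that can close again to the same 6-aryloxy pyranone, so both pathways should converge on 11.

Step 7
Reactants: 12 hept-1-yne
Product: 13 1-bromohept-1-yne
Conditions: NBS, AgNO3 (10 mol %), acetone, rt
Reagents that add atoms: N-bromosuccinimide, O=C1CCC(=O)N1Br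
Why: Silver-catalysed electrophilic bromination of a terminal alkyne through the silver acetylide, the standard preparation of 1-bromoalkynes; the volatile product is carried on in solution.

Step 8
Reactants: 13 1-bromohept-1-yne; 14 propiolic acid (prop-2-ynoic acid)
Product: 15 deca-2,4-diynoic acid
Conditions: CuCl (5 mol %), NH2OH·HCl, aq. EtNH2, MeOH, 0 °C to rt; then 1 M HCl
Reagents that add atoms: none
Why: Cadiot–Chodkiewicz coupling; the copper acetylide of the propiolate salt couples with the bromoalkyne while hydroxylamine keeps copper monovalent and suppresses homocoupling. As its ammonium carboxylate the three-carbon partner is a far poorer Michael acceptor toward the amine than a propiolic ester.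

Step 9
Reactants: 15 deca-2,4-diynoic acid
Product: 16 methyl deca-2,4-diynoate
Conditions: MeOH, H2SO4 (cat.), 40 °C
Reagents that add atoms: methanol, CO
Why: Fischer esterification; acid catalysis avoids base, under which methanol would add to the conjugated diyne. The light-sensitive acid is used crude and the ester is stored cold in solution.

Step 10
Reactants: 11 benzyl 2,4-bis(benzyloxy)-5-{[4-(benzyloxy)-2-oxo-2H-pyran-6-yl]oxy}-6-pentylbenzoate; 16 methyl deca-2,4-diynoate
Product: 18 methyl 4-(benzyloxy)-2-(hept-1-yn-1-yl)-6-[4,6-bis(benzyloxy)-3-(benzyloxycarbonyl)-2-pentylphenoxy]benzoate, via bridged lactone 17 (not isolated)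
Conditions: 16 (3 equiv), BHT (cat.), PhMe, 150 °C, sealed tube
Reagents that add atoms: none
Why: A thermal, normal-electron-demand, concerted but asynchronous (4+2) cycloaddition between the diene C3=C4–C5=C6 of pyranone 11 and the C2≡C3 triple bond of 16 should give bridged lactone 17, which at the reaction temperature loses CO2 by retro-(4+2) reaction to give arene 18. The closest known reaction type is the Diels–Alder reaction of 2-pyranones with alkynes followed by CO2 extrusion to benzoates; a 4-alkoxy-6-aryloxy diene of this kind is a new substrate for it. Ring A is closed intermolecularly by this cycloaddition, which forms C4a–C5 (pyranone C3 to ynoate C3) and C8–C8a (pyranone C6 to ynoate C2); no other ring is made. No stereocentre remains, because the two bridgehead centres of racemic 17 vanish on aromatisation. Regiochemistry: the 4-benzyloxy and 6-aryloxy donors make pyranone C3 the diene terminus with the largest HOMO coefficient, and it pairs with the β-carbon of the ynoate, which has the largest LUMO coefficient, so the ester ends up beside the aryloxy carbon and the heptynyl group beside C5–H. Site selectivity: only the proximal triple bond is directly conjugated to the ester; the distal one is less electron-poor, is flanked by the pentyl chain, and is saved for step 11. Because aromatisation is by loss of CO2, no substituent has to leave and the aryl–O bond stays intact; excess 16, a radical inhibitor and exclusion of nucleophiles limit diyne oligomerisation and ring opening of 11.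

Step 11
Reactants: 18 methyl 4-(benzyloxy)-2-(hept-1-yn-1-yl)-6-[4,6-bis(benzyloxy)-3-(benzyloxycarbonyl)-2-pentylphenoxy]benzoate
Product: 19 benzyl 2,4-bis(benzyloxy)-5-{[6-(benzyloxy)-1-oxo-3-pentyl-1H-isochromen-8-yl]oxy}-6-pentylbenzoate
Conditions: AuCl3 (5 mol %), MeCN, H2O (2 equiv), 50 °C
Reagents that add atoms: none
Why: Gold-catalysed 6-endo-dig oxycyclisation of an ortho-alkynylbenzoate: AuCl3 (trivalent gold) activates the alkyne and the ester carbonyl oxygen, made electron-rich by the para benzyloxy and ortho aryloxy groups, attacks the pentyl-bearing carbon. The resulting 1-methoxyisochromenylium ion gives up its methyl group to water as methanol and protodeauration places hydrogen at C4; the ring B benzyl ester has no alkyne within reach and is untouched.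

Step 12
Reactants: 19 benzyl 2,4-bis(benzyloxy)-5-{[6-(benzyloxy)-1-oxo-3-pentyl-1H-isochromen-8-yl]oxy}-6-pentylbenzoate
Product: 20 2,4-dihydroxy-5-[(6-hydroxy-1-oxo-3-pentyl-1H-isochromen-8-yl)oxy]-6-pentylbenzoic acid (CNP0439913.0)
Conditions: BCl3 (1 M in CH2Cl2), C6HMe5, CH2Cl2, −78 to 0 °C; then aq. NaHCO3, then pH 3
Reagents that add atoms: none
Why: Lewis-acid debenzylation with a cation scavenger; BCl3 cleaves the three aryl benzyl ethers and the benzyl ester, and pentamethylbenzene traps the benzyl cations by Friedel–Crafts alkylation so the electron-rich rings are not C-benzylated. The C3=C4 bond, which hydrogenation could touch, is not at risk, and the low temperature protects the decarboxylation-prone 2,4-dihydroxybenzoic acid.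

## Compound list

1 | olivetolic acid (2,4-dihydroxy-6-pentylbenzoic acid) | CCCCCc1cc(O)cc(O)c1C(=O)O | starting material
2 | benzyl 2,4-bis(benzyloxy)-6-pentylbenzoate | CCCCCc1cc(OCc2ccccc2)cc(OCc2ccccc2)c1C(=O)OCc1ccccc1 | intermediate
3 | benzyl 2,4-bis(benzyloxy)-5-bromo-6-pentylbenzoate | CCCCCc1c(Br)c(OCc2ccccc2)cc(OCc2ccccc2)c1C(=O)OCc1ccccc1 | intermediate
4 | benzyl 2,4-bis(benzyloxy)-6-pentyl-5-(4,4,5,5-tetramethyl-1,3,2-dioxaborolan-2-yl)benzoate | CCCCCc1c(B2OC(C)(C)C(C)(C)O2)c(OCc2ccccc2)cc(OCc2ccccc2)c1C(=O)OCc1ccccc1 | intermediate
5 | benzyl 2,4-bis(benzyloxy)-5-hydroxy-6-pentylbenzoate | CCCCCc1c(O)c(OCc2ccccc2)cc(OCc2ccccc2)c1C(=O)OCc1ccccc1 | intermediate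
6 | malonyl dichloride (propanedioyl dichloride) | O=C(Cl)CC(=O)Cl | starting material
7 | 6-chloro-4-hydroxy-2-oxo-2H-pyran-3-carbonyl chloride | O=C(Cl)c1c(O)cc(Cl)oc1=O | intermediate
8 | 6-chloro-4-hydroxy-2-oxo-2H-pyran-3-carboxylic acid | O=C(O)c1c(O)cc(Cl)oc1=O | intermediate
9 | 6-chloro-4-hydroxy-2H-pyran-2-one | O=c1cc(O)cc(Cl)o1 | intermediate
10 | 4-(benzyloxy)-6-chloro-2H-pyran-2-one | O=c1cc(OCc2ccccc2)cc(Cl)o1 | intermediate
11 | benzyl 2,4-bis(benzyloxy)-5-{[4-(benzyloxy)-2-oxo-2H-pyran-6-yl]oxy}-6-pentylbenzoate | O=c1cc(OCc2ccccc2)cc(Oc2c(OCc3ccccc3)cc(OCc3ccccc3)c(C(=O)OCc3ccccc3)c2CCCCC)o1 | intermediate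
12 | hept-1-yne | CCCCCC#C | starting material
13 | 1-bromohept-1-yne | CCCCCC#CBr | intermediate
14 | propiolic acid (prop-2-ynoic acid) | C#CC(=O)O | starting material
15 | deca-2,4-diynoic acid | CCCCCC#CC#CC(=O)O | intermediate
16 | methyl deca-2,4-diynoate | CCCCCC#CC#CC(=O)OC | intermediate
17 | methyl 1-[4,6-bis(benzyloxy)-3-(benzyloxycarbonyl)-2-pentylphenoxy]-8-(benzyloxy)-5-(hept-1-yn-1-yl)-3-oxo-2-oxabicyclo[2.2.2]octa-5,7-diene-6-carboxylate (racemic) | O=C1OC2(Oc3c(OCc4ccccc4)cc(OCc4ccccc4)c(C(=O)OCc4ccccc4)c3CCCCC)C=C(OCc3ccccc3)C1C(C#CCCCCC)=C2C(=O)OC | intermediate
18 | methyl 4-(benzyloxy)-2-(hept-1-yn-1-yl)-6-[4,6-bis(benzyloxy)-3-(benzyloxycarbonyl)-2-pentylphenoxy]benzoate | CCCCCC#Cc1cc(OCc2ccccc2)cc(Oc2c(OCc3ccccc3)cc(OCc3ccccc3)c(C(=O)OCc3ccccc3)c2CCCCC)c1C(=O)OC | intermediate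
19 | benzyl 2,4-bis(benzyloxy)-5-{[6-(benzyloxy)-1-oxo-3-pentyl-1H-isochromen-8-yl]oxy}-6-pentylbenzoate | CCCCCc1cc2cc(OCc3ccccc3)cc(Oc3c(OCc4ccccc4)cc(OCc4ccccc4)c(C(=O)OCc4ccccc4)c3CCCCC)c2c(=O)o1 | intermediate
20 | 2,4-dihydroxy-5-[(6-hydroxy-1-oxo-3-pentyl-1H-isochromen-8-yl)oxy]-6-pentylbenzoic acid (CNP0439913.0) | CCCCCc1cc2cc(O)cc(Oc3c(O)cc(O)c(C(=O)O)c3CCCCC)c2c(=O)o1 | target

## Step count and risk

Total step count: 12. Longest linear sequence: 7 steps (steps 1, 2, 3, 6, 10, 11, 12 from olivetolic acid). The pyranone branch (steps 4, 5) and the diynoate branch (steps 7, 8, 9) join at steps 6 and 10.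

Least certain steps:

**Step 10 (key step).** The most likely failure is thermal oligomerisation of the diynoate outrunning a cycloaddition that is slowed by the 4-alkoxy group and by the bulky aryloxy group at the reacting diene terminus. Partial addition across the distal triple bond is the second concern. The fallback removes the second triple bond from the dienophile and sets out from 11. Methyl propiolate is brominated (NBS, AgNO3, acetone) to methyl 3-bromoprop-2-ynoate F1, a strong lachrymator that is handled only in a hood, which is why it is not the first choice. Heating 11 with F1 in toluene at 110 °C should give, by the same cycloaddition, methyl 1-[4,6-bis(benzyloxy)-3-(benzyloxycarbonyl)-2-pentylphenoxy]-8-(benzyloxy)-5-bromo-3-oxo-2-oxabicyclo[2.2.2]octa-5,7-diene-6-carboxylate F2, and after loss of CO2 methyl 4-(benzyloxy)-2-bromo-6-[4,6-bis(benzyloxy)-3-(benzyloxycarbonyl)-2-pentylphenoxy]benzoate F3. Sonogashira coupling of F3 with hept-1-yne 12 (Pd(PPh3)2Cl2, CuI, Et3N, DMF, 60 °C) then returns to the route at 18.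

**Step 6.** The phenoxide, hindered by two ortho substituents, may attack the lactone carbonyl and open the ring without reclosure, and traces of water may hydrolyse the chloropyranone. The fallback builds the pyranone on the phenol and bypasses steps 4 and 5. It sets out from 5. 3-Oxopentanedioic acid is dehydrated with Ac2O to 2H-pyran-2,4,6(3H,5H)-trione (acetonedicarboxylic anhydride) F4. Phenol 5 opens F4 (CH2Cl2, rt to 40 °C) to 5-[4,6-bis(benzyloxy)-3-(benzyloxycarbonyl)-2-pentylphenoxy]-3,5-dioxopentanoic acid F5. Cyclodehydration (trifluoroacetic anhydride, CH2Cl2, 0 °C; acyl ketene, then 6π closure onto the aryl ester carbonyl) should give benzyl 2,4-bis(benzyloxy)-5-[(4-hydroxy-2-oxo-2H-pyran-6-yl)oxy]-6-pentylbenzoate F6. Mitsunobu benzylation of F6 (BnOH, PPh3, DIAD) returns to the route at 11.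

**Step 3.** Oxidative addition into the electron-rich C–Br bond between two ortho substituents may be slow, with protodebromination back to 2 competing. The fallback avoids the aryl halide and sets out from 2. Vilsmeier–Haack formylation (POCl3, DMF, 0 to 60 °C, then aq. NaOAc) should give benzyl 2,4-bis(benzyloxy)-5-formyl-6-pentylbenzoate F7, with the same positional preference as the bromination. Dakin-type Baeyer–Villiger oxidation (mCPBA, NaHCO3, CH2Cl2) would give benzyl 2,4-bis(benzyloxy)-5-(formyloxy)-6-pentylbenzoate F8, and mild methanolysis (K2CO3, MeOH, 0 °C) returns to the route at 5.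

**Step 11.** Closure may go 5-exo to the alkylidene phthalide, or the alkyne may be hydrated to a ketone. The fallback uses a halonium-induced closure, for which the 6-endo mode is firmly established with alkynyl benzoates, and sets out from 18. Iodine (MeCN, NaHCO3, rt) should give benzyl 2,4-bis(benzyloxy)-5-{[6-(benzyloxy)-4-iodo-1-oxo-3-pentyl-1H-isochromen-8-yl]oxy}-6-pentylbenzoate F10, with the methyl group leaving as iodomethane. Palladium-catalysed formate reduction of the C–I bond (Pd(OAc)2, PPh3, HCO2Na, DMF, 80 °C) returns to the route at 19.

**Step 8.** The amine may add to the propiolate or to the diynoic acid, the bromoalkyne may homocouple, and copper may promote decarboxylation. The fallback uses the most reliable partner for this coupling and sets out from 13. Coupling with prop-2-yn-1-ol under the same copper conditions should give deca-2,4-diyn-1-ol F9. Oxidation (TEMPO cat., PhI(OAc)2, MeCN/H2O) returns to the route at 15.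

**Step 12.** Cleavage of the benzyl ester may be incomplete at a temperature the product tolerates, and the liberated acid may decarboxylate on warming in the acidic medium. The fallback is neutral hydrogenolysis of 19 (H2, 1 atm, Pd/C, EtOAc, rt), stopped as soon as the four benzyl groups are gone so that the C3=C4 bond is not reduced. It runs from 19 to 20 directly and makes no new compound.

## Further compounds

F1 | step 10 | methyl 3-bromoprop-2-ynoate | BrC#CC(=O)OC
F2 | step 10 | methyl 1-[4,6-bis(benzyloxy)-3-(benzyloxycarbonyl)-2-pentylphenoxy]-8-(benzyloxy)-5-bromo-3-oxo-2-oxabicyclo[2.2.2]octa-5,7-diene-6-carboxylate (racemic) | O=C1OC2(Oc3c(OCc4ccccc4)cc(OCc4ccccc4)c(C(=O)OCc4ccccc4)c3CCCCC)C=C(OCc3ccccc3)C1C(Br)=C2C(=O)OC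
F3 | step 10 | methyl 4-(benzyloxy)-2-bromo-6-[4,6-bis(benzyloxy)-3-(benzyloxycarbonyl)-2-pentylphenoxy]benzoate | COC(=O)c1c(Br)cc(OCc2ccccc2)cc1Oc1c(OCc2ccccc2)cc(OCc2ccccc2)c(C(=O)OCc2ccccc2)c1CCCCC
F4 | step 6 | 2H-pyran-2,4,6(3H,5H)-trione (acetonedicarboxylic anhydride) | O=C1CC(=O)OC(=O)C1
F5 | step 6 | 5-[4,6-bis(benzyloxy)-3-(benzyloxycarbonyl)-2-pentylphenoxy]-3,5-dioxopentanoic acid | OC(=O)CC(=O)CC(=O)Oc1c(OCc2ccccc2)cc(OCc2ccccc2)c(C(=O)OCc2ccccc2)c1CCCCC
F6 | step 6 | benzyl 2,4-bis(benzyloxy)-5-[(4-hydroxy-2-oxo-2H-pyran-6-yl)oxy]-6-pentylbenzoate | O=c1cc(O)cc(Oc2c(OCc3ccccc3)cc(OCc3ccccc3)c(C(=O)OCc3ccccc3)c2CCCCC)o1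
F7 | step 3 | benzyl 2,4-bis(benzyloxy)-5-formyl-6-pentylbenzoate | CCCCCc1c(C=O)c(OCc2ccccc2)cc(OCc2ccccc2)c1C(=O)OCc1ccccc1
F8 | step 3 | benzyl 2,4-bis(benzyloxy)-5-(formyloxy)-6-pentylbenzoate | CCCCCc1c(OC=O)c(OCc2ccccc2)cc(OCc2ccccc2)c1C(=O)OCc1ccccc1
F9 | step 8 | deca-2,4-diyn-1-ol | CCCCCC#CC#CCO
F10 | step 11 | benzyl 2,4-bis(benzyloxy)-5-{[6-(benzyloxy)-4-iodo-1-oxo-3-pentyl-1H-isochromen-8-yl]oxy}-6-pentylbenzoate | CCCCCc1oc(=O)c2c(Oc3c(OCc4ccccc4)cc(OCc4ccccc4)c(C(=O)OCc4ccccc4)c3CCCCC)cc(OCc3ccccc3)cc2c1I
F0 | step 12 | none | none
A1 | alternative 1 | 4-[(6-benzyloxy-1-oxo-3-pentyl-1H-isochromen-8-yl)oxy]-3-hydroxy-5-pentylphenyl acetate | CCCCCc1cc2cc(OCc3ccccc3)cc(Oc3c(O)cc(OC(C)=O)cc3CCCCC)c2c(=O)o1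
A2 | alternative 1 | 1-[(6-benzyloxy-1-oxo-3-pentyl-1H-isochromen-8-yl)oxy]-2-pentylpent-1-en-4-yn-3-yl acetate (racemic, alkene geometry not fixed) | C#CC(OC(C)=O)C(CCCCC)=COc1cc(OCc2ccccc2)cc2cc(CCCCC)oc(=O)c12
A3 | alternative 2 | benzyl 5-(2-bromo-5-methoxyphenoxy)-2-hydroxy-4-oxo-6-pentylcyclohex-2-ene-1-carboxylate (enol form, diastereomer mixture) | CCCCCC1C(C(=O)OCc2ccccc2)C(O)=CC(=O)C1Oc1cc(OC)ccc1Br
A4 | alternative 2 | (Z)-3-(2-bromo-5-methoxyphenoxy)non-3-en-2-one | CC(=O)/C(Oc1cc(OC)ccc1Br)=C/CCCCC
A5 | alternative 3 | benzyl 2,4-dimethoxy-5-[(6-methoxy-3-pentyl-1-oxo-1H-isochromen-8-yl)oxy]-6-pentylbenzoate | CCCCCc1cc2cc(OC)cc(Oc3c(OC)cc(OC)c(C(=O)OCc4ccccc4)c3CCCCC)c2c(=O)o1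
A6 | alternative 3 | benzyl 2-bromo-3-[(3-chloro-6-methoxy-1-oxo-1H-isochromen-8-yl)oxy]-4,6-dimethoxybenzoate | Clc1cc2cc(OC)cc(Oc3c(OC)cc(OC)c(C(=O)OCc4ccccc4)c3Br)c2c(=O)o1
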